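The data were generated by integration for substances that don't exist; scatter was added.

In this closed, stirred vessel you can follow the substrate by what it has become, so take the closed mass balance as the zero of your scale.

| flask | substrate | gas phase | remark | time |
|---|---|---|---|---|
| delta | 43 mM | 12 mM (held) | the very flask that is asked about, followed so far |  |
| theta | 86 mM | 12 mM (held) | run made earlier |  |
| flask | 43 mM | 12 mM (held) |  | 25 min |

| run | time / min | target / % | side product / % |
|---|---|---|---|
| delta | 1.00 | 12.0 | 41.6 |
| delta | 2.00 | 20.5 | 59.3 |
| delta | 4.00 | 26.5 | 70.2 |
| delta | 6.00 | 27.8 | 72.0 |
| delta | 12.0 | 27.7 | 71.9 |
| theta | 2.00 | 18.1 | 61.1 |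
| theta | 4.00 | 24.1 | 72.5 |
| theta | 8.00 | 25.3 | 74.3 |
| theta | 12.0 | 25.1 | 74.9 |
| theta | 25.0 | 25.5 | 74.4 |

(standard deviation of a reading: 0.3 percentage points)

- why nothing more happens at 25 min, or that something still does (forward and back rates have come level / all of the substrate has reacted / it is still moving)
- amount of target at 25 min, in percent of the substrate charged
- amount of side product at 25 min, in percent of the substrate charged

- at the start none of the gas phase is in solution
- the reaction counts as stopped when no species that holds the substrate changes by six tenths of a point or more over the second half of the time

At 12.0 min of the delta run, which is this very flask followed so far, target and side product leave 0.4 percentage points unaccounted for: call this the open gap, the part of the substrate charged that is found in neither product. Now turn the question round. For the flask to be still moving at 25 min, or to stand level with substrate left over, this gap would have to stay clearly open, and for the first case it would have to reach the 0.6 points of the stopping rule, yet it reads below that, with each reading carrying an error of 0.3 points. The theta run, with its gap of 0.1 points at 25.0 min, shows target going from 25.3 % to 25.5 % after 8.00 min, so I expect the gap to close and the flask to stand at the last delta reading, 27.7 % of target and 71.9 % of side product.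

The forecast answers "all of the substrate has reacted" with 27.8 % of target and 72.1 % of side product, up to 0.2 points from my figures, reasoning “so no substrate is left”.

The flask gives "all of the substrate has reacted", with 27.8 % of target, 72.2 % of side product and 0 % of the substrate left, where the open gap of the delta run read 0.4 points.

    gas phase ⇌ dissolved gas, rate k1*(csat - [dissolved gas]) (kL = 0.0400 s⁻¹)
    substrate + dissolved gas → target (k = 0.490 L mol⁻¹ s⁻¹)
    substrate → side product (k = 0.00970 s⁻¹)

At 0.816 min the half-life of the substrate by the step to side product is 1.2 min against 2.8 min by the step to target, a factor of 2.38 in favour of the faster side product step, and this flask ends with 2.60 times as much side product as target. The neighbour flask charged with 170 mM of substrate closes its gap as well, with 0 % of the substrate left at 25.0 min, yet it holds 21.9 % of target against 78.1 % of side product.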